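**Assumption (one line):** germacrane numbering (C1–C10 ring, C11–C13 methylene-lactone carbons, C14 on C10, C15 on C4) is used for every intermediate, and compounds 1, 2, 5, 18 and 33 are bought (1 freshly distilled).

## Analysis of the target

The target is a heliangolide-type germacranolide. A ten-membered carbocycle (C1–C10) is trans-fused at C6–C7 to an α-methylene-γ-butyrolactone (O–C6, C7, C11=C13H2, C12=O). The ring carries a Z-trisubstituted C4=C5 alkene, a trans 1,10-epoxide with C10 quaternary, an isovalerate on C3 and a (2S,3R)-2,3-dimethyloxirane-2-carboxylate (the epoxide of tiglic acid) on C8. There are eight stereocentres: C1 (R), C3 (S), C6 (R), C7 (R), C8 (R), C10 (R) in the ring and C2′ (S), C3′ (R) in the side-chain epoxide. C6, C7 and C8 are contiguous: H6 and H7 are trans on the lactone, while the C8 oxygen stands to C7 as a cis-8,12-lactone would require, so the C7/C8 relationship cannot be set by ring-enforced trans addition. C3 is isolated from this triad by the alkene, and C1/C10 arise together from an E alkene. Sensitive groups are the exo-methylene lactone (adds thiols, amines, alkoxides and phosphines), two acid-labile epoxides, the allylic C3 ester, and the lactone itself, which can migrate to the C8 oxygen under base. The difficulty is a strained ten-membered ring with an E and a Z trisubstituted alkene, plus stereocentres that should not depend on unknown medium-ring conformations. The strategy rests on one feature: C3 is a carbinol bonded directly to C4, the fully substituted carbon of the Z alkene. The C3(=O)–C4=C5 enone can therefore be made from an acyl donor at C3 and a Z vinyl metal at C4, and C3 can be set afterwards by a chiral catalyst.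

## Retrosynthetic reasoning

**38 to 37.** The ring epoxide is removed first. It is the most acid-sensitive group and its precursor, the C1=C10 alkene of 37, is the only electron-rich, unhindered alkene in the molecule. A late peracid epoxidation needs only chemoselectivity and outer-face attack on an E-cyclodecene.

**37 to 29.** The two ester C–O bonds are cut next: the C8 ester to alcohol 32 and acid 36, the C3 ester to alcohol 30. Alcohol 30 is traced to ketone 29, because a planar C3 carbonyl next to a branched alkenyl group is a good substrate for catalyst-controlled reduction. This makes C3 independent of ring conformation.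

**29 to 28 (key disconnection).** The C3–C4 bond of the enone is cut to thioester–vinylstannane 28. Cutting here, and not at an sp3–sp3 bond, means that the ring closure creates no stereocentre and only has to transfer the Z geometry of the stannane. The three contiguous centres C6–C8 and the methylene lactone are already in place and act as rigid turn elements. The forward reaction must run under neutral conditions, because the C2 methylene of 29 lies between a ketone and an alkene and would isomerise with base.

**28 to 22.** Tin is introduced last, from vinyl iodide 27, because a vinylstannane would not survive the oxidations that turn the C3 carbinol of 23 into acid 25. Thioester 27 is made from 25 through an acid chloride and a silyl sulfide, since a free thiolate would add to the methylene lactone. The C3 oxygen is carried as a 4-methoxybenzyl ether (22), removable by oxidation beside the secondary silyl ether.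

**22 to 16.** The C4=C5 bond is cut by an α-iodo ylide olefination of aldehyde 17 with the ylide derived from 18. This sets the Z iodide directly and brings in C4 and C15. Aldehyde 17 comes from primary alcohol 16.

**16 to 13.** The lactone C12–O6 bond is opened to a methyl ester and a C5/C6 diol masked as the acetonide in 14. Unmasking the diol is planned to trigger lactonisation through the γ-oxygen, and it leaves C5 as the free carbinol needed for the olefination. The C8 hydroxyl of 13 is silylated before this, so it cannot compete for the ester.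

**13 to 4 + 11.** The C7–C8 bond is cut by a Barbier-type allylation of aldehyde 11 with allylic bromide 4. This places the acrylate (C11–C13) directly, so no late α-methylenation is needed. The Z geometry of 4 is expected to give the syn C7/C8 relationship through a closed transition state, and the dioxolane stereocentre of 4 (future C6) is expected to direct the face at C7. C6 itself comes from the chiral pool.

**4 and 11 to starting materials.** Bromide 4 comes from 1 and 2 by a Morita–Baylis–Hillman reaction (C7–C11 bond) and allylic transposition of the adduct 3. Aldehyde 11 comes from alkyne 5 by syn-methylalumination and two-carbon homologation of the alkenyl metal, which fixes the E geometry of C1=C10, followed by a protecting-group exchange and oxidation (8, 9, 10).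

**36 to 33.** The epoxy acid is traced through epoxy alcohol 35 to allylic alcohol 34 and tiglic acid 33. The E alkene of 33 gives the cis-dimethyl epoxide, and a Sharpless epoxidation sets both centres.

## Alternatives that were turned down

**Alternative 1:** Disconnection of the lactone C6–O and the C3–O ester bonds across a C3=C4–C5=C6 ring diene. In the forward step, Pd(OAc)2 with benzoquinone would make the carboxylic acid of triene acid A2 attack C6 and then deliver isovalerate to C3 of the π-allyl, giving A1, which is identical with 37.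
- For: one oxidation forms the lactone, the C3 ester and the Z alkene, and A1 is a single epoxidation from the target. No redox adjustment or protection at C3 is needed. On step economy after ring formation it is stronger than the chosen route.
- Against: it does not say how the ten-membered ring of A2, with a cis,cis-1,3-diene beside an E alkene and the C7/C8 centres, is to be made; that ring is harder than the target's. Divalent palladium can also bind the more electron-rich C1=C10 alkene. The C3/C6 relationship depends on the face of a π-allyl in a flexible medium ring and on internal versus external delivery of the carboxylate. The allylic isovalerate formed can ionise again.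
- Comparison: the chosen strategy gives up the double C–O bond formation but offers a defined ring-forming bond and a catalyst-controlled C3.

**Alternative 2:** Disconnection of C5–C6 and the lactone C–O bond. In the forward step, CrCl2 with catalytic NiCl2 would turn the Z vinyl iodide of iodo aldehyde A4 into a vinylchromium that adds to the C6 aldehyde; the chromium alkoxide then closes the lactone, giving A3.
- For: Nozaki–Hiyama–Kishi closure is the best-precedented way to make medium rings from a vinyl iodide and an aldehyde. It retains the Z geometry, tolerates esters, and allows C3 to be set in the open chain. On precedent for the ring closure itself it is stronger than an acyl cross-coupling.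
- Against: C6 is created in the cyclisation and must come out anti to the C7 substituent; only Felkin preference or ring conformation controls this. The C6 aldehyde is α-branched and can epimerise. A3 lacks C13, so the methylene must be added late by enolate chemistry in a molecule carrying an isovalerate and a skipped diene.
- Comparison: the chosen route carries the methylene lactone from an early allylation and fixes C6 with C7 and C8 before the ring is closed, at the price of a less proven closure.

**Alternative 3:** Disconnection of C8–C9 with reconnection of C6 to C1, a retro-[3,3] shift. In the forward step, the potassium alkoxide of dialkenyl cyclohexenol A6 undergoes an anionic oxy-Cope rearrangement to cyclodecadienone A5.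
- For: this is a classic, strain-tolerant entry to cyclodecenones. The chair transition state sets the E C1=C10 alkene and the C8 centre, and the enolate is formed regiospecifically at C7. On ring formation it is the strongest of the four.
- Against: A5 has a ketone at C6 and a methylene at C7. The C11–C13 unit must be added by enolate alkylation and C6 reduced to the trans-lactone relationship, both under conformational control of a flexible ring. A6 is not a simple carvone derivative (the isopropenyl and methyl groups sit on the wrong carbons), and its vinyl addition must be trans-selective. About eight steps remain after the ring is formed (alkylation, reduction, lactonisation, two deprotections, two acylations, epoxidation).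
- Comparison: in the chosen route only the final epoxidation depends on ring conformation.

Key step: step 16

## Route

Step 1
Reactants: 1 (R)-2,2-dimethyl-1,3-dioxolane-4-carbaldehyde; 2 methyl acrylate
Product: 3 methyl 2-{[(4R)-2,2-dimethyl-1,3-dioxolan-4-yl](hydroxy)methyl}prop-2-enoate (both carbinol epimers)
Conditions: DABCO (1,4-diazabicyclo[2.2.2]octane, 0.5 equiv), 2 (3 equiv), 1,4-dioxane/H2O 1:1, rt
Reagents that add atoms: none
Why: Morita–Baylis–Hillman reaction forms C7–C11 and installs the acrylate; the new carbinol centre is destroyed in step 2, so its configuration is irrelevant, and the dioxolane centre (future C6) comes unchanged from the chiral pool.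

Step 2
Reactants: 3 methyl 2-{[(4R)-2,2-dimethyl-1,3-dioxolan-4-yl](hydroxy)methyl}prop-2-enoate
Product: 4 methyl (2Z)-2-(bromomethyl)-3-[(4S)-2,2-dimethyl-1,3-dioxolan-4-yl]prop-2-enoate
Conditions: NBS, Me2S, CH2Cl2, 0 °C to rt
Reagents that add atoms: N-bromosuccinimide, O=C1CCC(=O)N1Br
Why: Corey–Kim-type activation of the allylic alcohol followed by bromide attack with allylic transposition; both epimers of 3 converge on the (Z)-2-(bromomethyl)alkenoate, the usual outcome for Baylis–Hillman adducts, and the neutral conditions spare the acetonide.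

Step 3
Reactants: 5 tert-butyl(but-3-yn-1-yloxy)dimethylsilane
Product: 8 (3E)-6-{[tert-butyl(dimethyl)silyl]oxy}-4-methylhex-3-en-1-ol, via alkenylalane 6 (not isolated), via lithium alkenylalanate 7 (not isolated)
Conditions: Me3Al (2.5 equiv), Cp2ZrCl2 (0.2 equiv), CH2Cl2, −20 °C to rt; evaporate; n-BuLi, THF/hexane, −78 °C; ethylene oxide, −78 to 0 °C
Reagents that add atoms: trimethylaluminium, C[Al](C)C; ethylene oxide, C1CO1
Why: Negishi zirconium-catalysed syn-carboalumination puts the methyl (C14) on the internal alkyne carbon and fixes the E geometry of C1=C10; the alanate opens the epoxide with retention at the vinyl carbon, adding C2 and C3.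

Step 4
Reactants: 8 (3E)-6-{[tert-butyl(dimethyl)silyl]oxy}-4-methylhex-3-en-1-ol
Product: 9 tert-butyl({(3E)-6-[(4-methoxybenzyl)oxy]-3-methylhex-3-en-1-yl}oxy)dimethylsilane
Conditions: NaH, 4-methoxybenzyl chloride, Bu4NI (cat.), THF/DMF, 0 °C to rt
Reagents that add atoms: 4-methoxybenzyl chloride, COc1ccc(CCl)cc1
Why: Williamson etherification of the primary alcohol; the 4-methoxybenzyl ether masks C3–O until after the olefination and is later removed oxidatively beside a secondary silyl ether.

Step 5
Reactants: 9 tert-butyl({(3E)-6-[(4-methoxybenzyl)oxy]-3-methylhex-3-en-1-yl}oxy)dimethylsilane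
Product: 10 (3E)-6-[(4-methoxybenzyl)oxy]-3-methylhex-3-en-1-ol
Conditions: Bu4NF, THF, 0 °C to rt
Reagents that add atoms: none
Why: Fluoride cleavage of the primary silyl ether frees the C8 carbinol; the benzyl-type ether and the alkene are inert.

Step 6
Reactants: 10 (3E)-6-[(4-methoxybenzyl)oxy]-3-methylhex-3-en-1-ol
Product: 11 (3E)-6-[(4-methoxybenzyl)oxy]-3-methylhex-3-enal
Conditions: Dess–Martin periodinane, NaHCO3, CH2Cl2, 0 °C; used at once
Reagents that add atoms: none
Why: Buffered Dess–Martin oxidation gives the β,γ-unsaturated aldehyde without base, so the alkene does not move into conjugation.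

Step 7
Reactants: 4 methyl (2Z)-2-(bromomethyl)-3-[(4S)-2,2-dimethyl-1,3-dioxolan-4-yl]prop-2-enoate; 11 (3E)-6-[(4-methoxybenzyl)oxy]-3-methylhex-3-enal
Product: 13 methyl (3R,4R,6E)-3-[(4S)-2,2-dimethyl-1,3-dioxolan-4-yl]-4-hydroxy-9-[(4-methoxybenzyl)oxy]-6-methyl-2-methylidenenon-6-enoate, via allylindium dibromide 12 (not isolated)
Conditions: In powder (1.5 equiv), THF/H2O 1:1, rt, neutral work-up
Reagents that add atoms: none
Why: Indium-mediated Barbier allylation through the γ-carbon forms C7–C8; the Z-allylindium reacts through a closed six-membered transition state with the aldehyde chain equatorial, which gives the syn C7/C8 adduct, and C7 is set relative to C6 by the dioxolane, whose hydrogen eclipses the alkene (allylic 1,3-strain) so that the aldehyde enters anti to the C6–O bond.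

Step 8
Reactants: 13 methyl (3R,4R,6E)-3-[(4S)-2,2-dimethyl-1,3-dioxolan-4-yl]-4-hydroxy-9-[(4-methoxybenzyl)oxy]-6-methyl-2-methylidenenon-6-enoate
Product: 14 methyl (3S,4R,6E)-4-{[tert-butyl(dimethyl)silyl]oxy}-3-[(4S)-2,2-dimethyl-1,3-dioxolan-4-yl]-9-[(4-methoxybenzyl)oxy]-6-methyl-2-methylidenenon-6-enoate
Conditions: TBSOTf, 2,6-lutidine, CH2Cl2, −78 to 0 °C
Reagents that add atoms: tert-butyldimethylsilyl triflate, CC(C)(C)[Si](C)(C)OS(=O)(=O)C(F)(F)F
Why: Silylation of the hindered C8 hydroxyl with the triflate; it must come before the diol is unmasked so that only O6 can lactonise (the C7 descriptor changes from R to S only because the silyloxy branch now ranks first).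

Step 9
Reactants: 14 methyl (3S,4R,6E)-4-{[tert-butyl(dimethyl)silyl]oxy}-3-[(4S)-2,2-dimethyl-1,3-dioxolan-4-yl]-9-[(4-methoxybenzyl)oxy]-6-methyl-2-methylidenenon-6-enoate
Product: 16 (4S,5S)-4-{(1R,3E)-1-{[tert-butyl(dimethyl)silyl]oxy}-6-[(4-methoxybenzyl)oxy]-3-methylhex-3-en-1-yl}-5-(hydroxymethyl)-3-methylideneoxolan-2-one, via dihydroxy ester 15 (not isolated)
Conditions: pyridinium p-toluenesulfonate (0.3 equiv), MeOH, 45 °C; then toluene, 50 °C
Reagents that add atoms: none
Why: Acid-catalysed transacetalisation frees the C5/C6 diol and the secondary C6 hydroxyl closes the γ-lactone on the acrylate ester (five-membered ring favoured over the δ-lactone through O5); the C6/C7 relationship set in step 7 makes the lactone trans, and the hindered secondary silyl ether and the benzyl ether survive.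

Step 10
Reactants: 16 (4S,5S)-4-{(1R,3E)-1-{[tert-butyl(dimethyl)silyl]oxy}-6-[(4-methoxybenzyl)oxy]-3-methylhex-3-en-1-yl}-5-(hydroxymethyl)-3-methylideneoxolan-2-one
Product: 17 (2S,3S)-3-{(1R,3E)-1-{[tert-butyl(dimethyl)silyl]oxy}-6-[(4-methoxybenzyl)oxy]-3-methylhex-3-en-1-yl}-4-methylidene-5-oxooxolane-2-carbaldehyde
Conditions: Dess–Martin periodinane, NaHCO3, CH2Cl2, 0 °C to rt; used at once
Reagents that add atoms: none
Why: Neutral oxidation of the primary alcohol to the C5 aldehyde; no base is present, so the C6 centre next to the aldehyde is not epimerised.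

Step 11
Reactants: 17 (2S,3S)-3-{(1R,3E)-1-{[tert-butyl(dimethyl)silyl]oxy}-6-[(4-methoxybenzyl)oxy]-3-methylhex-3-en-1-yl}-4-methylidene-5-oxooxolane-2-carbaldehyde; 18 ethyltriphenylphosphonium bromide
Product: 22 (4S,5S)-4-{(1R,3E)-1-{[tert-butyl(dimethyl)silyl]oxy}-6-[(4-methoxybenzyl)oxy]-3-methylhex-3-en-1-yl}-5-[(1Z)-2-iodoprop-1-en-1-yl]-3-methylideneoxolan-2-one, via ethylidene ylide 19 (not isolated), via iodoethylphosphonium iodide 20 (not isolated), via iodoethylidene ylide 21 (not isolated)
Conditions: 18, n-BuLi, THF, −78 to 0 °C; I2, −78 °C; NaN(SiMe3)2, −78 to −20 °C; then 17, −78 °C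
Reagents that add atoms: iodine, II
Why: Stork–Zhao-type Wittig olefination with the α-iodo ylide forms C4=C5 and brings in C15; the unstabilised ylide gives the Z-iodoalkene (iodine cis to C6) under kinetic control, and at −78 °C the aldehyde reacts far faster than the methylene lactone.

Step 12
Reactants: 22 (4S,5S)-4-{(1R,3E)-1-{[tert-butyl(dimethyl)silyl]oxy}-6-[(4-methoxybenzyl)oxy]-3-methylhex-3-en-1-yl}-5-[(1Z)-2-iodoprop-1-en-1-yl]-3-methylideneoxolan-2-one
Product: 23 (4S,5S)-4-[(1R,3E)-1-{[tert-butyl(dimethyl)silyl]oxy}-6-hydroxy-3-methylhex-3-en-1-yl]-5-[(1Z)-2-iodoprop-1-en-1-yl]-3-methylideneoxolan-2-one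
Conditions: DDQ, CH2Cl2/pH 7 buffer 10:1, 0 °C to rt
Reagents that add atoms: none
Why: Oxidative cleavage of the 4-methoxybenzyl ether; the vinyl iodide, silyl ether, methylene lactone and trisubstituted alkene are not oxidised by the quinone.

Step 13
Reactants: 23 (4S,5S)-4-[(1R,3E)-1-{[tert-butyl(dimethyl)silyl]oxy}-6-hydroxy-3-methylhex-3-en-1-yl]-5-[(1Z)-2-iodoprop-1-en-1-yl]-3-methylideneoxolan-2-one
Product: 25 (3E,6R)-6-{[tert-butyl(dimethyl)silyl]oxy}-6-{(2S,3S)-2-[(1Z)-2-iodoprop-1-en-1-yl]-4-methylidene-5-oxooxolan-3-yl}-4-methylhex-3-enoic acid, via aldehyde 24 (not isolated)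
Conditions: (2,2,6,6-tetramethylpiperidin-1-yl)oxyl (0.2 equiv), PhI(OAc)2 (2.5 equiv), MeCN/H2O 1:1, rt
Reagents that add atoms: water, O
Why: Oxoammonium oxidation of the primary homoallylic alcohol to the acid through the aldehyde hydrate; the medium is weakly acidic, so the β,γ-alkene stays in place and the vinyl iodide is untouched.

Step 14
Reactants: 25 (3E,6R)-6-{[tert-butyl(dimethyl)silyl]oxy}-6-{(2S,3S)-2-[(1Z)-2-iodoprop-1-en-1-yl]-4-methylidene-5-oxooxolan-3-yl}-4-methylhex-3-enoic acid
Product: 27 S-ethyl (3E,6R)-6-{[tert-butyl(dimethyl)silyl]oxy}-6-{(2S,3S)-2-[(1Z)-2-iodoprop-1-en-1-yl]-4-methylidene-5-oxooxolan-3-yl}-4-methylhex-3-enethioate, via acid chloride 26 (not isolated)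
Conditions: 1-chloro-N,N,2-trimethylprop-1-en-1-amine, CH2Cl2, 0 °C; then EtSSiMe3, 0 °C to rt
Reagents that add atoms: (ethylthio)trimethylsilane, CCS[Si](C)(C)C
Why: Neutral acid chloride formation with the chloroenamine, then acylation of the silyl sulfide; no free thiolate or amine base is present, so there is no thia-Michael addition to the methylene lactone and no base-induced shift of the β,γ-alkene.

Step 15
Reactants: 27 S-ethyl (3E,6R)-6-{[tert-butyl(dimethyl)silyl]oxy}-6-{(2S,3S)-2-[(1Z)-2-iodoprop-1-en-1-yl]-4-methylidene-5-oxooxolan-3-yl}-4-methylhex-3-enethioate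
Product: 28 S-ethyl (3E,6R)-6-{[tert-butyl(dimethyl)silyl]oxy}-4-methyl-6-{(2S,3S)-4-methylidene-5-oxo-2-[(1Z)-2-(tributylstannyl)prop-1-en-1-yl]oxolan-3-yl}hex-3-enethioate
Conditions: (Bu3Sn)2 (2 equiv), Pd2(dba)3·CHCl3 (5 mol %), iPr2NEt, N-methylpyrrolidone, rt to 40 °C, dark
Reagents that add atoms: hexabutylditin, CCCC[Sn](CCCC)(CCCC)[Sn](CCCC)(CCCC)CCCC
Why: Palladium-catalysed stannylation of the vinyl iodide with retention of the Z geometry; the thioester C–S bond does not couple with tin under zerovalent palladium in the absence of a cuprous carboxylate, so tin can be introduced last.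

Step 16
Reactants: 28 S-ethyl (3E,6R)-6-{[tert-butyl(dimethyl)silyl]oxy}-4-methyl-6-{(2S,3S)-4-methylidene-5-oxo-2-[(1Z)-2-(tributylstannyl)prop-1-en-1-yl]oxolan-3-yl}hex-3-enethioate
Product: 29 (6R,7S,8R)-8-{[tert-butyl(dimethyl)silyl]oxy}-3-oxogermacra-1(10)E,4Z,11(13)-trien-12,6-olide
Conditions: Pd(PPh3)4 (20 mol %), CuO2PPh2 (2 equiv), THF, 50 °C, 28 added by syringe pump over 12 h to 1 mM
Reagents that add atoms: none
Why: The thiophilic cuprous diphenylphosphinate activates the thioester so that zerovalent palladium inserts into the acyl C–S bond, and it also takes the thiolate and the tin residue; the vinyl group passes from tin via copper to palladium with retention, and reductive elimination joins C3 to C4. The closest known reactions are the palladium-catalysed, cuprous-carboxylate-mediated ketone synthesis from thioesters and organostannanes and acyl Stille macrocyclisations; closing a ten-membered carbocycle this way extends their ring-size range. The ring is closed as a macrocyclisation: intramolecular transmetallation gives an eleven-membered palladacycle, which contracts to the ten-membered carbocycle on C–C reductive elimination. No stereocentre is formed. The step needs ring closure to win over oligomerisation, which is secured by high dilution and slow addition and helped by the Z vinyl unit, the trans-lactone and the E alkene acting as turn elements. It needs retention of the Z vinyl and E alkene geometries, which follows from stereoretentive transmetallation and the absence of base. It needs the acidic C2 methylene, the methylene lactone and the silyl ether to survive, which the neutral medium allows. The enone is reduced at once in step 17.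

Step 17
Reactants: 29 (6R,7S,8R)-8-{[tert-butyl(dimethyl)silyl]oxy}-3-oxogermacra-1(10)E,4Z,11(13)-trien-12,6-olide
Product: 30 (3S,6R,7S,8R)-8-{[tert-butyl(dimethyl)silyl]oxy}-3-hydroxygermacra-1(10)E,4Z,11(13)-trien-12,6-olide
Conditions: (R)-1-methyl-3,3-diphenyltetrahydro-1H,3H-pyrrolo[1,2-c][1,3,2]oxazaborole [(R)-Me-CBS, 1 equiv], catecholborane (2 equiv), toluene, −78 °C
Reagents that add atoms: none
Why: Corey–Bakshi–Shibata 1,2-reduction of the enone; the α-methyl alkenyl side acts as the large group and the C2 methylene as the small one, so the (R)-catalyst (which gives (S)-1-phenylethanol from acetophenone) is expected to give the 3S carbinol, and catecholborane at −78 °C does not hydroborate the alkenes.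

Step 18
Reactants: 30 (3S,6R,7S,8R)-8-{[tert-butyl(dimethyl)silyl]oxy}-3-hydroxygermacra-1(10)E,4Z,11(13)-trien-12,6-olide
Product: 31 (3S,6R,7S,8R)-8-{[tert-butyl(dimethyl)silyl]oxy}-3-[(3-methylbutanoyl)oxy]germacra-1(10)E,4Z,11(13)-trien-12,6-olide
Conditions: 3-methylbutanoyl chloride, pyridine, DMAP (cat.), CH2Cl2, 0 °C
Reagents that add atoms: 3-methylbutanoyl chloride, CC(C)CC(=O)Cl
Why: Standard acylation of the allylic secondary alcohol with retention at C3.

Step 19
Reactants: 31 (3S,6R,7S,8R)-8-{[tert-butyl(dimethyl)silyl]oxy}-3-[(3-methylbutanoyl)oxy]germacra-1(10)E,4Z,11(13)-trien-12,6-olide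
Product: 32 (3S,6R,7R,8R)-8-hydroxy-3-[(3-methylbutanoyl)oxy]germacra-1(10)E,4Z,11(13)-trien-12,6-olide
Conditions: HF·pyridine, pyridine/THF, 0 °C to rt
Reagents that add atoms: none
Why: Acidic fluoride desilylation; a basic fluoride source is avoided because the C8 alkoxide could attack the lactone carbonyl and shift the lactone to O8.

Step 20
Reactants: 33 tiglic acid [(2E)-2-methylbut-2-enoic acid]
Product: 34 (2E)-2-methylbut-2-en-1-ol
Conditions: LiAlH4, Et2O, 0 °C to rt
Reagents that add atoms: none
Why: Hydride reduction of the acid to the allylic alcohol with the E geometry retained.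

Step 21
Reactants: 34 (2E)-2-methylbut-2-en-1-ol
Product: 35 [(2R,3R)-2,3-dimethyloxiran-2-yl]methanol
Conditions: Ti(OiPr)4 (10 mol %), D-(−)-diisopropyl tartrate (12 mol %), t-BuOOH, 4 Å molecular sieves, CH2Cl2, −20 °C
Reagents that add atoms: tert-butyl hydroperoxide, CC(C)(C)OO
Why: Sharpless asymmetric epoxidation; L-(+)-tartrates turn E-2,3-disubstituted allylic alcohols into (2S,3S)-epoxy alcohols, so the D-(−)-tartrate delivers the (2R,3R) product, and the E alkene fixes the two methyl groups cis.

Step 22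
Reactants: 35 [(2R,3R)-2,3-dimethyloxiran-2-yl]methanol
Product: 36 (2S,3R)-2,3-dimethyloxirane-2-carboxylic acid
Conditions: RuCl3·xH2O (2 mol %), NaIO4 (3 equiv), MeCN/EtOAc/H2O, rt
Reagents that add atoms: sodium periodate, [Na+].[O-]I(=O)(=O)=O; water, O
Why: Ruthenium tetroxide oxidation of the primary epoxy alcohol to the glycidic acid without touching the ring; the C2 descriptor changes from R to S only because the carboxyl now outranks the ring carbon.

Step 23
Reactants: 32 (3S,6R,7R,8R)-8-hydroxy-3-[(3-methylbutanoyl)oxy]germacra-1(10)E,4Z,11(13)-trien-12,6-olide; 36 (2S,3R)-2,3-dimethyloxirane-2-carboxylic acid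
Product: 37 (3S,6R,7R,8R)-8-{[(2S,3R)-2,3-dimethyloxirane-2-carbonyl]oxy}-3-[(3-methylbutanoyl)oxy]germacra-1(10)E,4Z,11(13)-trien-12,6-olide
Conditions: 36 (2 equiv), N,N'-dicyclohexylcarbodiimide, DMAP (0.3 equiv), CH2Cl2, 0 °C to rt
Reagents that add atoms: none
Why: Steglich esterification with retention at C8; the acid has no α-hydrogen, so it cannot epimerise, and the mild conditions limit lactone migration to O8.

Step 24
Reactants: 37 (3S,6R,7R,8R)-8-{[(2S,3R)-2,3-dimethyloxirane-2-carbonyl]oxy}-3-[(3-methylbutanoyl)oxy]germacra-1(10)E,4Z,11(13)-trien-12,6-olide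
Product: 38 (1R,3S,6R,7R,8R,10R)-8-{[(2S,3R)-2,3-dimethyloxirane-2-carbonyl]oxy}-1,10-epoxy-3-[(3-methylbutanoyl)oxy]germacra-4Z,11(13)-dien-12,6-olide (CNP0167461.3)
Conditions: mCPBA (1.1 equiv), NaHCO3, CH2Cl2, 0 °C
Reagents that add atoms: 3-chloroperoxybenzoic acid, OOC(=O)c1cccc(Cl)c1
Why: Prilezhaev epoxidation of the most electron-rich alkene (C4=C5 is deactivated by two allylic acyloxy groups, C11=C13 is electron-poor); syn addition to the E alkene gives the trans epoxide, and attack on the exposed outer face of the E-cyclodecene is expected to give the 1R,10R isomer, the arrangement common among 1(10)-epoxy heliangolides.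

## Compound list

1 | (R)-2,2-dimethyl-1,3-dioxolane-4-carbaldehyde | O=C[C@H]1COC(C)(C)O1 | starting material
2 | methyl acrylate | C=CC(=O)OC | starting material
3 | methyl 2-{[(4R)-2,2-dimethyl-1,3-dioxolan-4-yl](hydroxy)methyl}prop-2-enoate (carbinol epimers) | C=C(C(=O)OC)C(O)[C@H]1COC(C)(C)O1 | intermediate
4 | methyl (2Z)-2-(bromomethyl)-3-[(4S)-2,2-dimethyl-1,3-dioxolan-4-yl]prop-2-enoate | COC(=O)/C(CBr)=C/[C@H]1COC(C)(C)O1 | intermediate
5 | tert-butyl(but-3-yn-1-yloxy)dimethylsilane | C#CCCO[Si](C)(C)C(C)(C)C | starting material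
6 | [(1E)-4-{[tert-butyl(dimethyl)silyl]oxy}-2-methylbut-1-en-1-yl]dimethylalumane | C/C(CCO[Si](C)(C)C(C)(C)C)=C\[Al](C)C | intermediate
7 | lithium butyl[(1E)-4-{[tert-butyl(dimethyl)silyl]oxy}-2-methylbut-1-en-1-yl]dimethylaluminate | [Li+].CCCC[Al-](C)(C)/C=C(\C)CCO[Si](C)(C)C(C)(C)C | intermediate
8 | (3E)-6-{[tert-butyl(dimethyl)silyl]oxy}-4-methylhex-3-en-1-ol | OCC/C=C(\C)CCO[Si](C)(C)C(C)(C)C | intermediate
9 | tert-butyl({(3E)-6-[(4-methoxybenzyl)oxy]-3-methylhex-3-en-1-yl}oxy)dimethylsilane | COc1ccc(COCC/C=C(\C)CCO[Si](C)(C)C(C)(C)C)cc1 | intermediate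
10 | (3E)-6-[(4-methoxybenzyl)oxy]-3-methylhex-3-en-1-ol | COc1ccc(COCC/C=C(\C)CCO)cc1 | intermediate
11 | (3E)-6-[(4-methoxybenzyl)oxy]-3-methylhex-3-enal | COc1ccc(COCC/C=C(\C)CC=O)cc1 | intermediate
12 | {(2Z)-3-[(4S)-2,2-dimethyl-1,3-dioxolan-4-yl]-2-(methoxycarbonyl)prop-2-en-1-yl}indium dibromide (representative formula) | COC(=O)/C(C[In](Br)Br)=C/[C@H]1COC(C)(C)O1 | intermediate
13 | methyl (3R,4R,6E)-3-[(4S)-2,2-dimethyl-1,3-dioxolan-4-yl]-4-hydroxy-9-[(4-methoxybenzyl)oxy]-6-methyl-2-methylidenenon-6-enoate | C=C(C(=O)OC)[C@@H]([C@H]1COC(C)(C)O1)[C@H](O)C/C(C)=C/CCOCc1ccc(OC)cc1 | intermediate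
14 | methyl (3S,4R,6E)-4-{[tert-butyl(dimethyl)silyl]oxy}-3-[(4S)-2,2-dimethyl-1,3-dioxolan-4-yl]-9-[(4-methoxybenzyl)oxy]-6-methyl-2-methylidenenon-6-enoate | C=C(C(=O)OC)[C@@H]([C@H]1COC(C)(C)O1)[C@H](O[Si](C)(C)C(C)(C)C)C/C(C)=C/CCOCc1ccc(OC)cc1 | intermediate
15 | methyl (3S,4R,6E)-4-{[tert-butyl(dimethyl)silyl]oxy}-3-[(1S)-1,2-dihydroxyethyl]-9-[(4-methoxybenzyl)oxy]-6-methyl-2-methylidenenon-6-enoate | C=C(C(=O)OC)[C@@H]([C@H](O)CO)[C@H](O[Si](C)(C)C(C)(C)C)C/C(C)=C/CCOCc1ccc(OC)cc1 | intermediate
16 | (4S,5S)-4-{(1R,3E)-1-{[tert-butyl(dimethyl)silyl]oxy}-6-[(4-methoxybenzyl)oxy]-3-methylhex-3-en-1-yl}-5-(hydroxymethyl)-3-methylideneoxolan-2-one | C=C1C(=O)O[C@H](CO)[C@H]1[C@H](O[Si](C)(C)C(C)(C)C)C/C(C)=C/CCOCc1ccc(OC)cc1 | intermediate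
17 | (2S,3S)-3-{(1R,3E)-1-{[tert-butyl(dimethyl)silyl]oxy}-6-[(4-methoxybenzyl)oxy]-3-methylhex-3-en-1-yl}-4-methylidene-5-oxooxolane-2-carbaldehyde | C=C1C(=O)O[C@H](C=O)[C@H]1[C@H](O[Si](C)(C)C(C)(C)C)C/C(C)=C/CCOCc1ccc(OC)cc1 | intermediate
18 | ethyltriphenylphosphonium bromide | CC[P+](c1ccccc1)(c1ccccc1)c1ccccc1.[Br-] | starting material
19 | ethylidenetriphenylphosphorane | CC=P(c1ccccc1)(c1ccccc1)c1ccccc1 | intermediate
20 | (1-iodoethyl)triphenylphosphonium iodide | CC(I)[P+](c1ccccc1)(c1ccccc1)c1ccccc1.[I-] | intermediate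
21 | (1-iodoethylidene)triphenylphosphorane | CC(I)=P(c1ccccc1)(c1ccccc1)c1ccccc1 | intermediate
22 | (4S,5S)-4-{(1R,3E)-1-{[tert-butyl(dimethyl)silyl]oxy}-6-[(4-methoxybenzyl)oxy]-3-methylhex-3-en-1-yl}-5-[(1Z)-2-iodoprop-1-en-1-yl]-3-methylideneoxolan-2-one | C=C1C(=O)O[C@H](/C=C(/C)I)[C@H]1[C@H](O[Si](C)(C)C(C)(C)C)C/C(C)=C/CCOCc1ccc(OC)cc1 | intermediate
23 | (4S,5S)-4-[(1R,3E)-1-{[tert-butyl(dimethyl)silyl]oxy}-6-hydroxy-3-methylhex-3-en-1-yl]-5-[(1Z)-2-iodoprop-1-en-1-yl]-3-methylideneoxolan-2-one | C=C1C(=O)O[C@H](/C=C(/C)I)[C@H]1[C@H](O[Si](C)(C)C(C)(C)C)C/C(C)=C/CCO | intermediate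
24 | (3E,6R)-6-{[tert-butyl(dimethyl)silyl]oxy}-6-{(2S,3S)-2-[(1Z)-2-iodoprop-1-en-1-yl]-4-methylidene-5-oxooxolan-3-yl}-4-methylhex-3-enal | C=C1C(=O)O[C@H](/C=C(/C)I)[C@H]1[C@H](O[Si](C)(C)C(C)(C)C)C/C(C)=C/CC=O | intermediate
25 | (3E,6R)-6-{[tert-butyl(dimethyl)silyl]oxy}-6-{(2S,3S)-2-[(1Z)-2-iodoprop-1-en-1-yl]-4-methylidene-5-oxooxolan-3-yl}-4-methylhex-3-enoic acid | C=C1C(=O)O[C@H](/C=C(/C)I)[C@H]1[C@H](O[Si](C)(C)C(C)(C)C)C/C(C)=C/CC(=O)O | intermediate
26 | (3E,6R)-6-{[tert-butyl(dimethyl)silyl]oxy}-6-{(2S,3S)-2-[(1Z)-2-iodoprop-1-en-1-yl]-4-methylidene-5-oxooxolan-3-yl}-4-methylhex-3-enoyl chloride | C=C1C(=O)O[C@H](/C=C(/C)I)[C@H]1[C@H](O[Si](C)(C)C(C)(C)C)C/C(C)=C/CC(=O)Cl | intermediate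
27 | S-ethyl (3E,6R)-6-{[tert-butyl(dimethyl)silyl]oxy}-6-{(2S,3S)-2-[(1Z)-2-iodoprop-1-en-1-yl]-4-methylidene-5-oxooxolan-3-yl}-4-methylhex-3-enethioate | C=C1C(=O)O[C@H](/C=C(/C)I)[C@H]1[C@H](O[Si](C)(C)C(C)(C)C)C/C(C)=C/CC(=O)SCC | intermediate
28 | S-ethyl (3E,6R)-6-{[tert-butyl(dimethyl)silyl]oxy}-4-methyl-6-{(2S,3S)-4-methylidene-5-oxo-2-[(1Z)-2-(tributylstannyl)prop-1-en-1-yl]oxolan-3-yl}hex-3-enethioate | C=C1C(=O)O[C@H](/C=C(/C)[Sn](CCCC)(CCCC)CCCC)[C@H]1[C@H](O[Si](C)(C)C(C)(C)C)C/C(C)=C/CC(=O)SCC | intermediate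
29 | (6R,7S,8R)-8-{[tert-butyl(dimethyl)silyl]oxy}-3-oxogermacra-1(10)E,4Z,11(13)-trien-12,6-olide | C=C1C(=O)O[C@@H]2/C=C(/C)C(=O)C/C=C(\C)C[C@@H](O[Si](C)(C)C(C)(C)C)[C@@H]12 | intermediate
30 | (3S,6R,7S,8R)-8-{[tert-butyl(dimethyl)silyl]oxy}-3-hydroxygermacra-1(10)E,4Z,11(13)-trien-12,6-olide | C=C1C(=O)O[C@@H]2/C=C(/C)[C@@H](O)C/C=C(\C)C[C@@H](O[Si](C)(C)C(C)(C)C)[C@@H]12 | intermediate
31 | (3S,6R,7S,8R)-8-{[tert-butyl(dimethyl)silyl]oxy}-3-[(3-methylbutanoyl)oxy]germacra-1(10)E,4Z,11(13)-trien-12,6-olide | C=C1C(=O)O[C@@H]2/C=C(/C)[C@@H](OC(=O)CC(C)C)C/C=C(\C)C[C@@H](O[Si](C)(C)C(C)(C)C)[C@@H]12 | intermediate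
32 | (3S,6R,7R,8R)-8-hydroxy-3-[(3-methylbutanoyl)oxy]germacra-1(10)E,4Z,11(13)-trien-12,6-olide | C=C1C(=O)O[C@@H]2/C=C(/C)[C@@H](OC(=O)CC(C)C)C/C=C(\C)C[C@@H](O)[C@@H]12 | intermediate
33 | tiglic acid | C/C=C(\C)C(=O)O | starting material
34 | (2E)-2-methylbut-2-en-1-ol | C/C=C(\C)CO | intermediate
35 | [(2R,3R)-2,3-dimethyloxiran-2-yl]methanol | OC[C@@]1(C)O[C@@H]1C | intermediate
36 | (2S,3R)-2,3-dimethyloxirane-2-carboxylic acid | OC(=O)[C@@]1(C)O[C@@H]1C | intermediate
37 | (3S,6R,7R,8R)-8-{[(2S,3R)-2,3-dimethyloxirane-2-carbonyl]oxy}-3-[(3-methylbutanoyl)oxy]germacra-1(10)E,4Z,11(13)-trien-12,6-olide | C=C1C(=O)O[C@@H]2/C=C(/C)[C@@H](OC(=O)CC(C)C)C/C=C(\C)C[C@@H](OC(=O)[C@@]3(C)O[C@@H]3C)[C@@H]12 | intermediate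
38 | CNP0167461.3, (1R,3S,6R,7R,8R,10R)-8-{[(2S,3R)-2,3-dimethyloxirane-2-carbonyl]oxy}-1,10-epoxy-3-[(3-methylbutanoyl)oxy]germacra-4Z,11(13)-dien-12,6-olide | C=C1C(=O)O[C@@H]2/C=C(/C)[C@@H](OC(=O)CC(C)C)C[C@H]3O[C@]3(C)C[C@@H](OC(=O)[C@@]3(C)O[C@@H]3C)[C@@H]12 | target

## Step count and least certain steps

Total step count: 24. Longest linear sequence: 19 steps (steps 3–19, 23 and 24, from 5).

**Step 16 (key step).** Ring closure may lose to intermolecular coupling, because a ten-membered ring with two trisubstituted alkenes is strained. The acylpalladium stage may also lose carbon monoxide, since this would lead to an allyl system, or the β,γ-alkene may drift into conjugation with the new ketone. Fallback: the same C3–C4 bond is closed by a Nozaki–Hiyama–Kishi reaction. Alcohol 23 is oxidised with Dess–Martin periodinane to aldehyde 24, which is isolated. CrCl2 with NiCl2 (1 mol %) in DMSO/THF at high dilution adds the vinyl iodide to the aldehyde and gives the C3-epimeric ring alcohols F1. Dess–Martin oxidation of F1 returns to 29; the 3S epimer of F1 is 30 itself.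

**Step 7.** Facial selectivity at C7 relative to the dioxolane may be low or reversed, for example by indium chelation to the ring oxygen, which would bring the aldehyde in syn to the C6–O bond. The closed transition state may leak to the anti C7/C8 adduct, and the C8 hydroxyl may lactonise early. Fallback: ring-enforced control of C6/C7 followed by inversion at C8.
- Adduct 3 is treated with pyridinium p-toluenesulfonate in methanol to give the hydroxy lactone diol F2.
- The primary alcohol of F2 is tritylated (trityl chloride, pyridine) to F3.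
- NBS/Me2S converts F3 with allylic transposition into the bromomethyl butenolide F4.
- CrCl2 in THF couples F4 with 11. The butenolide carbon attacks anti to the ring substituent, which fixes the trans C6/C7 relationship, and the chair transition state of the E-locked allylchromium gives the C8-epimeric alcohol F5.
- Mitsunobu reaction of F5 with formic acid (PPh3, diisopropyl azodicarboxylate) inverts C8 to the formate F6. KHCO3 in aqueous methanol gives the alcohol F7, and TBSOTf/2,6-lutidine gives the silyl ether F8.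
- Detritylation of F8 with formic acid in ether rejoins the route at 16.

**Step 11.** The basic, nucleophilic ylide may epimerise C6 next to the aldehyde or add to the methylene lactone, and the iodo ylide may partly lose iodine and give the plain propenyl compound. Fallback: base-free olefination followed by selective coupling.
- Aldehyde 17 with CBr4/PPh3 gives the dibromoalkene F9.
- MeZnCl with PdCl2(DPEphos) replaces the bromine trans to C6 and gives the Z bromoalkene F10.
- (Bu3Sn)2 with Pd(PPh3)4 in toluene at 80 °C gives the Z stannane F11.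
- Iododestannylation of F11 with I2 in CH2Cl2 at 0 °C returns, with retention, to 22.

**Step 17.** The conformation of the ten-membered enone may override the catalyst and give the 3R alcohol or a mixture, and the acidic C2 methylene may allow isomerisation before reduction. Fallback: substrate-controlled reduction of 29 (NaBH4, CeCl3·7H2O, MeOH/THF, −78 °C). If this gives the 3R alcohol F12, Mitsunobu esterification of F12 with 3-methylbutanoic acid (PPh3, diisopropyl azodicarboxylate) inverts C3 and leads directly to 31.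

**Step 24.** The peracid may attack the face that gives the 1S,10S epoxide if the reactive conformer differs from that assumed, and the C4=C5 alkene may be over-oxidised. Fallback: reagent-controlled epoxidation of 37 with the D-fructose-derived Shi ketone and Oxone (KHSO5 triple salt) in buffered MeCN/dimethoxymethane at 0 °C. This ketone gives R,R epoxides from trans and trisubstituted alkenes, and the reaction leads straight to 38 without a new intermediate.

## Further compounds

F1 | step 16 | (3RS,6R,7S,8R)-8-{[tert-butyl(dimethyl)silyl]oxy}-3-hydroxygermacra-1(10)E,4Z,11(13)-trien-12,6-olide (C3 epimers) | C=C1C(=O)O[C@@H]2/C=C(/C)C(O)C/C=C(\C)C[C@@H](O[Si](C)(C)C(C)(C)C)[C@@H]12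
F2 | step 7 | (5R)-4-hydroxy-5-(hydroxymethyl)-3-methylideneoxolan-2-one (C4 epimers) | C=C1C(=O)O[C@H](CO)C1O
F3 | step 7 | (5R)-4-hydroxy-3-methylidene-5-[(trityloxy)methyl]oxolan-2-one (C4 epimers) | C=C1C(=O)O[C@H](COC(c2ccccc2)(c2ccccc2)c2ccccc2)C1O
F4 | step 7 | (5S)-3-(bromomethyl)-5-[(trityloxy)methyl]furan-2(5H)-one | BrCC1=C[C@@H](COC(c2ccccc2)(c2ccccc2)c2ccccc2)OC1=O
F5 | step 7 | trans-lactone with 8-epi hydroxyl: 4-{(1S,3E)-1-hydroxy-6-[(4-methoxybenzyl)oxy]-3-methylhex-3-en-1-yl}-3-methylidene-5-[(trityloxy)methyl]oxolan-2-one | C=C1C(=O)O[C@H](COC(c2ccccc2)(c2ccccc2)c2ccccc2)[C@H]1[C@@H](O)C/C(C)=C/CCOCc2ccc(OC)cc2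
F6 | step 7 | C8-inverted formate: (1R,3E)-6-[(4-methoxybenzyl)oxy]-3-methyl-1-{4-methylidene-5-oxo-2-[(trityloxy)methyl]oxolan-3-yl}hex-3-en-1-yl formate | C=C1C(=O)O[C@H](COC(c2ccccc2)(c2ccccc2)c2ccccc2)[C@H]1[C@H](OC=O)C/C(C)=C/CCOCc2ccc(OC)cc2
F7 | step 7 | 4-{(1R,3E)-1-hydroxy-6-[(4-methoxybenzyl)oxy]-3-methylhex-3-en-1-yl}-3-methylidene-5-[(trityloxy)methyl]oxolan-2-one | C=C1C(=O)O[C@H](COC(c2ccccc2)(c2ccccc2)c2ccccc2)[C@H]1[C@H](O)C/C(C)=C/CCOCc2ccc(OC)cc2
F8 | step 7 | 4-{(1R,3E)-1-{[tert-butyl(dimethyl)silyl]oxy}-6-[(4-methoxybenzyl)oxy]-3-methylhex-3-en-1-yl}-3-methylidene-5-[(trityloxy)methyl]oxolan-2-one | C=C1C(=O)O[C@H](COC(c2ccccc2)(c2ccccc2)c2ccccc2)[C@H]1[C@H](O[Si](C)(C)C(C)(C)C)C/C(C)=C/CCOCc2ccc(OC)cc2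
F9 | step 11 | 4-{(1R,3E)-1-{[tert-butyl(dimethyl)silyl]oxy}-6-[(4-methoxybenzyl)oxy]-3-methylhex-3-en-1-yl}-5-(2,2-dibromoethenyl)-3-methylideneoxolan-2-one | C=C1C(=O)O[C@H](C=C(Br)Br)[C@H]1[C@H](O[Si](C)(C)C(C)(C)C)C/C(C)=C/CCOCc2ccc(OC)cc2
F10 | step 11 | 5-[(1Z)-2-bromoprop-1-en-1-yl]-4-{(1R,3E)-1-{[tert-butyl(dimethyl)silyl]oxy}-6-[(4-methoxybenzyl)oxy]-3-methylhex-3-en-1-yl}-3-methylideneoxolan-2-one | C=C1C(=O)O[C@H](/C=C(/C)Br)[C@H]1[C@H](O[Si](C)(C)C(C)(C)C)C/C(C)=C/CCOCc2ccc(OC)cc2
F11 | step 11 | 4-{(1R,3E)-1-{[tert-butyl(dimethyl)silyl]oxy}-6-[(4-methoxybenzyl)oxy]-3-methylhex-3-en-1-yl}-3-methylidene-5-[(1Z)-2-(tributylstannyl)prop-1-en-1-yl]oxolan-2-one | C=C1C(=O)O[C@H](/C=C(/C)[Sn](CCCC)(CCCC)CCCC)[C@H]1[C@H](O[Si](C)(C)C(C)(C)C)C/C(C)=C/CCOCc2ccc(OC)cc2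
F12 | step 17 | (3R,6R,7S,8R)-8-{[tert-butyl(dimethyl)silyl]oxy}-3-hydroxygermacra-1(10)E,4Z,11(13)-trien-12,6-olide | C=C1C(=O)O[C@@H]2/C=C(/C)[C@H](O)C/C=C(\C)C[C@@H](O[Si](C)(C)C(C)(C)C)[C@@H]12
F0 | step 24 | none | none
A1 | alternative 1 | 1(10)-alkene analogue of the target (identical with 37) | C=C1C(=O)O[C@@H]2/C=C(/C)[C@@H](OC(=O)CC(C)C)C/C=C(\C)C[C@@H](OC(=O)[C@@]3(C)O[C@@H]3C)[C@@H]12
A2 | alternative 1 | 8-{[(2S,3R)-2,3-dimethyloxirane-2-carbonyl]oxy}germacra-1(10)E,3Z,5Z,11(13)-tetraen-12-oic acid | C=C(C(=O)O)[C@H]1/C=C\C(C)=C/C/C=C(\C)C[C@H]1OC(=O)[C@@]2(C)O[C@@H]2C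
A3 | alternative 2 | 8-{[tert-butyl(dimethyl)silyl]oxy}-3-[(3-methylbutanoyl)oxy]-13-norgermacra-1(10)E,4Z-dien-12,6-olide | C1C(=O)O[C@@H]2/C=C(/C)[C@@H](OC(=O)CC(C)C)C/C=C(\C)C[C@@H](O[Si](C)(C)C(C)(C)C)[C@@H]12
A4 | alternative 2 | methyl (6E,10Z)-4-{[tert-butyl(dimethyl)silyl]oxy}-3-formyl-11-iodo-6,10-dimethyl-9-[(3-methylbutanoyl)oxy]undeca-6,10-dienoate | COC(=O)C[C@@H](C=O)[C@H](O[Si](C)(C)C(C)(C)C)C/C(C)=C/C[C@H](OC(=O)CC(C)C)/C(C)=C\I
A5 | alternative 3 | 3-{[tert-butyl(dimethyl)silyl]oxy}-8-[(4-methoxybenzyl)oxy]-4,10-dimethylcyclodeca-1(10)E,4Z-dien-6-one (germacrane numbering) | O=C1C[C@H](OCc2ccc(OC)cc2)C/C(C)=C/C[C@H](O[Si](C)(C)C(C)(C)C)/C(C)=C\1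
A6 | alternative 3 | 4-{[tert-butyl(dimethyl)silyl]oxy}-1-{(E)-2-[(4-methoxybenzyl)oxy]ethenyl}-3-methyl-6-(prop-1-en-2-yl)cyclohex-2-en-1-ol (trans dialkenyl) | O[C@]1(/C=C/OCc2ccc(OC)cc2)C=C(C)[C@@H](O[Si](C)(C)C(C)(C)C)C[C@@H]1C(C)=C
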